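## Structural features

The target is a branched profisetinidin tetraflavanoid in which a central (+)-catechin (unit 3, 2R,3S, C4 a methylene) carries one fisetinidol (unit 4) on C8 and a fisetinidol–fisetinidol chain (units 2 and 1) on C6. All three interflavanyl bonds run from C4 of a 5-deoxyflavan-3-ol to an aromatic carbon, (4α→8) once and (4α→6) twice. Each fisetinidol unit has three adjacent stereocentres, C2–C3–C4, in the all-trans arrangement (2R,3S, 3,4-trans, 2,4-cis) with C4 a crowded diarylmethine, and with the two centres of catechin there are eleven. Thirteen phenolic hydroxyls (four catechols, three resorcinol-type rings A and one phloroglucinol-type ring A) make the free compound air- and base-sensitive, strong acid cleaves the C4–aryl bonds, and C2 can epimerise in base once a 4'-hydroxyl is free. The real difficulty is regiocontrol of three C4–aryl bonds among many nucleophilic ring positions (C6 against C8 of unit 3, and C6 of unit 2 against the chemically equivalent C6 of unit 4), together with control of nine new stereocentres as three all-trans triads without oligomer mixtures. The key step uses the fact that in each fisetinidol unit the atoms O1–C8a–C4a–C4 with the lower arene on C4 form the pattern of an ortho-quinone methide of ring A, while C2–C3 with ring B is a former E-styrene, so O1–C2 and C3–C4 of ring C can be made together, first in unit 4 on C8 of catechin. Because an enol ether would bind through the wrong carbon, the C3 oxygen has to enter as a silyl group on the alkene carbon that becomes C3.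

## Logic of the disconnections

35 to 34: the sixteen O–CH2Ph bonds (thirteen phenolic, three secondary) are cut. The free polyphenol tolerates neither organolithium reagents nor cation-forming acids and oxidises in air, so all hydroxyls travel as benzyl ethers and are released in one neutral operation. The gain is that every earlier intermediate is a lipophilic, chromatographable ether. The forward step must cleave only O–benzyl bonds and spare the benzylic C2–O1 and C4–aryl bonds.

34 to 32 (through 33): the C3–O bond of unit 1 is traced to a C3–Si bond. Silicon directs the regiochemistry of ring formation and is exchanged for oxygen with retention, so the 3S configuration is already fixed in 32. The gain is one 2π partner, 13, for all three units. The forward oxidation must be faster than β-elimination of O1 from the silicon-bearing carbon.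

32 to 30 and 13 (through 31), then 30 to 28 and 7 (through 29): O1–C2 and C3–C4 of unit 1 are cut, then the bond between the carbinol carbon (the later C4 of unit 1) and C6 of unit 2. This reduces 32 to 28 plus the two small pieces 7 and 13. The demand is a bromine on C6 of unit 2 and nowhere else. It cannot be introduced by late bromination, because C6 of unit 4 is an equivalent position, so it must come in with 20.

28 to 27 to 25 (through 26), then 25 to 23 and 13 (through 24), then 23 to 18 and 20 (through 21 and 22): the benzyl ether and the C3–O bond of unit 2 are traced back to silicon, ring C of unit 2 is cut at O1–C2 and C3–C4, and the carbinol carbon is cut from C6 of unit 3. The gain is 18 plus 13 and 20. The demand is a bromine on C6 of unit 3 that has survived everything before, and an aryllithium that adds to the aldehyde faster than it exchanges with the aryl bromide of 22.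

18 to 17 to 15 (through 16): the 3-O-benzyl bond and then the C3–O bond of unit 4 are traced back to C3–Si. Oxidising at once gives a fully etherified 18 with no alkoxide in the later organolithium steps, and it tests the silicon-to-oxygen exchange on the smallest substrate. The demand is as for 34 to 32.

15 to 9 and 13 (through 14), the key disconnection: O1–C2 and C3–C4 of unit 4 are cut. The ring, two skeletal bonds and three stereocentres fall away together, leaving a carbinol and an alkene. The forward step must control regiochemistry (silicon carbon to C4), relative configuration (all-trans) and the face of 14, and must avoid loss of silicon and Friedel–Crafts self-condensation. For that reason 9 carries bromine on C6.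

9 to 4 and 7 (through 8), then 4 to 3 to 2 to 1: the bond between the carbinol carbon and C8 of unit 3 is cut, then the two carbon–halogen bonds and the five benzyl ethers. Iodine on C8 and bromine on C6 allow one halogen to be exchanged for lithium while the other stays as block and later handle. The demands are C8-selective iodination, bromination of C6 without disturbing C–I, and iodine–lithium exchange that leaves C–Br alone.

13 to 11 and 12, 11 to 10, 7 to 6 to 5, 20 to 19: the Si–C bond and one C–H bond across the alkyne are cut, then the alkyne carbon from the aldehyde carbon, then the O–Na bond of 7 and one benzyl ether in each aldehyde. All pieces become commercial materials. The demands are E-selective, terminal hydrosilylation, benzylation of the 4-hydroxyl only, and a salt 7 that is dry and free of hydride, since it is used in two separate carbinol-forming steps.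

## Other disconnections considered

Alternative 1: the three O1–C2 bonds of units 1, 2 and 4 are cut at once. In the forward direction Ag2O would oxidise three 4-hydroxy-3-benzyloxybenzyl groups to para-quinone methides, and each neighbouring ring A phenol would add to its methide carbon (6-exo-trig oxa-Michael closure). This would give the tetradeca-O-benzyl ether A1 with free 4'-hydroxyls on units 1, 2 and 4.
- In its favour: three rings close in one operation, the C3 oxygen is present from the start in a lactic-acid-type chain, and only hydrogenolysis would remain. On step count after the key step and on the absence of a silicon-to-oxygen exchange it is better than the chosen plan.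
- The 2,3-trans relation could settle under reversible closure, which is equal to the chosen plan in likely outcome.
- Against it: the step forms only C–O bonds. All three crowded C4–aryl bonds and the C3/C4 relationships would have to be built beforehand on open chains, with no ring to relay stereochemistry, so the main difficulty is moved and not removed.
- The substrate would carry free ring A phenols ortho to tertiary diarylmethine C–H bonds. Ag2O could oxidise these to ortho-quinone methides and so destroy C4.
- The 4'-hydroxyl must be told apart from the 3'-hydroxyl on three rings.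
- Comparison: the chosen plan makes C3–C4, O1–C2 and all three stereocentres of a unit in one step from two simple partners. Alternative 1 is more convergent at the end but much longer before its key step.

Alternative 2: O1–C2 of unit 2 is cut and the C3 oxygen is traced to acetate delivered in the same step; ring C would come from a five-membered benzofuran ring. In the forward direction Zn(OAc)2 would assist loss of a benzylic mesylate with participation of the furan oxygen, and acetate would open the oxiranium ion at the former furan C2. This would give the bromo acetate A2, 6-bromo-tri-O-benzylfisetinidol 3-acetate-(4α→6)-8-bromo-penta-O-benzylcatechin.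
- In its favour: the transfer is stereospecific (two inversions), so C2 and C3 would follow from the substrate and not from a catalyst. On reliability of stereochemical transfer it is equal or better.
- Oxygen arrives on C3 at the right oxidation level, which is better than a masked hydroxyl.
- The two bromines of A2 are handles of the same kind as in the chosen plan, an equal point.
- Against it: the mesylate carbon is benzylic to a dialkoxyphenyl ring, so plain ionisation can compete with participation and erode stereospecificity.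
- Acetate may open the oxiranium ion at the more cationic benzylic carbon and return a five-membered ring.
- The substrate already needs the crowded C4–aryl bond and three adjacent stereocentres, so the hardest bond lies outside the key step.
- An acetate would have to be exchanged before organolithium chemistry.
- Comparison: per unit this costs more steps than the two-step carbinol/cycloaddition sequence, and it forms one bond where the chosen step forms two.

Alternative 3: C3–C4 of unit 4 is cut. In the forward direction Bu4NF would activate a diarylmethyl trimethylsilane on C8 of unit 3, and the benzylic carbanion equivalent would add to a tethered α-aryloxy aldehyde (6-exo-trig). This would close ring C and give the dimer A3 with a free 3-hydroxyl.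
- In its favour: the 3-hydroxyl forms directly, which is better than the silicon detour.
- The closure is intramolecular, so regiochemistry is not in question, which is equal or better.
- A3 is the bromine-free counterpart of 17, so the later logic would be the same.
- Against it: the polarity is mismatched. The future C4 lies between two very electron-rich arenes, so a carbanion there is poorly stabilised, and protodesilylation may win.
- The α-aryl-α-aryloxy aldehyde can lose its C2 configuration through the enolate under basic fluoride.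
- The C3/C4 relationship would rest on a cyclic transition state with no strong control element.
- O1–C2 and the C4–C8 bond must exist beforehand, which means a chiral benzylic aryl ether and a silane between two arenes.
- Comparison: one bond and two stereocentres are formed against two bonds and three stereocentres in the chosen step, and the preparation of the substrate is clearly longer.

Key step: step 9

Assumptions and remarks on the chemistry:
- Structure check: the target reads as fisetinidol-(4α→6)-fisetinidol-(4α→6)-[fisetinidol-(4α→8)]-catechin, every fisetinidol unit 2R,3S with 3,4-trans and 2,4-cis substituents. The skeletons of 9 and 15 agree with it, with silicon in 15 on the face of the later 3-hydroxyl.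
- Design point 1: the carbinol 9 carries bromine on C6 of the catechin ring. It blocks the only phloroglucinol-type CH against Friedel–Crafts attack on the quinone methide and is the handle for unit 2.
- Design point 2: the bromine for C6 of unit 2 is brought in with aldehyde 20. A late bromination could not distinguish C6 of unit 2 from C6 of unit 4.
- Design point 3: the phenolic aldehydes react as sodium phenoxides, so that no aryllithium is lost to the acidic phenol. Salt 7 is needed in two carbinol-forming steps and is therefore prepared once as a dry, storable solid; salt 22 is needed once and is made in the flask.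
- TRIP is 3,3'-bis(2,4,6-triisopropylphenyl)-1,1'-binaphthalene-2,2'-diyl hydrogen phosphate. The sense of induction with this 2π partner cannot be predicted with certainty; the enantiomer meant in steps 9, 14 and 18 is the one that gives the 4α adduct.
- 5-Bromo-2,4-dihydroxybenzaldehyde (19) is taken as commercial.

## Route

Step 1
Reactants: 1 (+)-catechin
Product: 2 3,5,7,3',4'-penta-O-benzylcatechin
Conditions: NaH, BnBr, DMF, −20 °C → rt
Reagents that add atoms: benzyl bromide, BrCc1ccccc1
Why: Williamson etherification of four phenoxides and the secondary alkoxide; benzyl bromide is present before the base, so each phenoxide is trapped as it forms and the 4'-phenoxide has no time to open ring C, which keeps C2 and C3 as in catechin.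

Step 2
Reactants: 2 3,5,7,3',4'-penta-O-benzylcatechin
Product: 3 8-iodo-3,5,7,3',4'-penta-O-benzylcatechin
Conditions: NIS (1.05 equiv), CH2Cl2, −20 → 0 °C, dark
Reagents that add atoms: N-iodosuccinimide, O=C1CCC(=O)N1I
Why: Electrophilic aromatic iodination of the phloroglucinol-type ring A; C8 is the established first site of halogenation of 5,7-di-O-alkylflavans, and the large iodine electrophile should avoid C6 between two benzyloxy groups still more, while the catechol diether ring B is far less activated.

Step 3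
Reactants: 3 8-iodo-3,5,7,3',4'-penta-O-benzylcatechin
Product: 4 6-bromo-8-iodo-3,5,7,3',4'-penta-O-benzylcatechin
Conditions: NBS (1.05 equiv), CH2Cl2, −40 → 0 °C, dark
Reagents that add atoms: N-bromosuccinimide, O=C1CCC(=O)N1Br
Why: Electrophilic aromatic bromination of the last free position of ring A, C6, which is activated by three oxygens and is the known second halogenation site of catechin ethers; low temperature and one equivalent limit ipso attack at the C–I carbon.

Step 4
Reactants: 5 2,4-dihydroxybenzaldehyde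
Product: 6 4-(benzyloxy)-2-hydroxybenzaldehyde
Conditions: BnBr (1.05 equiv), NaHCO3, KI (cat.), MeCN, 80 °C
Reagents that add atoms: benzyl bromide, BrCc1ccccc1
Why: Williamson etherification under weak base; the 2-hydroxyl is held in a hydrogen bond to the aldehyde and stays protonated, so only the 4-hydroxyl is alkylated.

Step 5
Reactants: 6 4-(benzyloxy)-2-hydroxybenzaldehyde
Product: 7 sodium 5-(benzyloxy)-2-formylphenolate
Conditions: NaH (1.0 equiv), THF, 0 °C → rt; evaporation, solid washed with pentane, dried in vacuo, stored under argon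
Reagents that add atoms: sodium hydride, [Na+].[H-]
Why: Irreversible acid–base reaction of the phenol, acidified by the ortho formyl group, with hydride (H2 leaves). The chelated sodium 2-formylphenolate is a stable salt that can be dried and stored, so one batch serves the carbinol-forming steps 6 and 17 and no aryllithium is later lost to an acidic proton.

Step 6
Reactants: 4 6-bromo-8-iodo-3,5,7,3',4'-penta-O-benzylcatechin; 7 sodium 5-(benzyloxy)-2-formylphenolate
Product: 9 (6-bromo-3,5,7,3',4'-penta-O-benzylcatechin-8-yl)(4-benzyloxy-2-hydroxyphenyl)methanol as a mixture of carbinol epimers, via aryllithium 8 (not isolated)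
Conditions: 4, n-BuLi (1.0 equiv), THF, −78 °C, 10 min; then 7 (1.2 equiv) in THF, −78 → −20 °C; aq NH4Cl; SiO2 deactivated by Et3N
Reagents that add atoms: none
Why: Halogen–lithium exchange is far faster at C–I than at C–Br, so 8 keeps its bromine (meta to lithium, no aryne); 1,2-addition of the aryllithium to the aldehyde of 7, whose phenol is masked as the sodium salt, gives the doubly benzylic carbinol. The carbinol centre is formed without control, which does not matter because step 9 planarises it.

Step 7
Reactants: 10 3,4-bis(benzyloxy)benzaldehyde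
Product: 11 1,2-bis(benzyloxy)-4-ethynylbenzene
Conditions: dimethyl (1-diazo-2-oxopropyl)phosphonate, K2CO3, MeOH/THF, rt
Reagents that add atoms: dimethyl (1-diazo-2-oxopropyl)phosphonate, COP(=O)(OC)C(=[N+]=[N-])C(C)=O
Why: Seyferth–Gilbert homologation in the Ohira–Bestmann form: methanolysis frees the diazomethylphosphonate anion, which adds to the non-enolisable aldehyde; loss of phosphate and N2 and a 1,2-hydrogen shift give the terminal alkyne.

Step 8
Reactants: 11 1,2-bis(benzyloxy)-4-ethynylbenzene; 12 benzyldimethylsilane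
Product: 13 (E)-benzyl[2-(3,4-bis(benzyloxy)phenyl)ethenyl]dimethylsilane
Conditions: Pt2[(CH2=CHSiMe2)2O]3 (0.5 mol %, zerovalent platinum), P(t-Bu)3 (1 mol %), THF, rt
Reagents that add atoms: none
Why: Platinum-catalysed hydrosilylation of a terminal alkyne; syn addition of Si–H fixes the E geometry, and the bulky phosphine directs silicon to the terminal carbon.

Step 9
Reactants: 9 (6-bromo-3,5,7,3',4'-penta-O-benzylcatechin-8-yl)(4-benzyloxy-2-hydroxyphenyl)methanol; 13 (E)-benzyl[2-(3,4-bis(benzyloxy)phenyl)ethenyl]dimethylsilane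
Product: 15 7,3',4'-tri-O-benzyl-3-deoxy-3-(benzyldimethylsilyl)fisetinidol-(4α→8)-6-bromo-3,5,7,3',4'-penta-O-benzylcatechin, via quinone methide 14 (not isolated)
Conditions: TRIP (10 mol %), 13 (2.5 equiv), 5 Å MS, toluene, 0 °C → rt, 9 added slowly
Reagents that add atoms: none
Why: Proposed new method: the closest known reaction is the chiral phosphoric acid-catalysed [4+2] cycloaddition of ortho-quinone methides, made in the flask from ortho-hydroxybenzhydrols, with styrenes to 2,4-cis-diarylchromans; new here is a β-silylstyrene as the 2π partner with silicon kept on the new ring. The acid ionises the doubly benzylic carbinol of 9 (either epimer) and the free ring A phenol turns the cation into the neutral quinone methide 14 (oxadiene O=C8a–C4a=C4), which stays hydrogen-bonded to the chiral phosphate. The silicon-bearing carbon of 13 attacks C4, because the charge that then builds on the other alkene carbon is benzylic to the dialkoxyphenyl ring and β to silicon, and the ring A oxygen closes on that carbon; ring C therefore closes as a six-membered ring by an asynchronous inverse-electron-demand hetero-Diels–Alder addition (4π oxadiene plus 2π alkene, O1–C2 and C3–C4 formed). C2 and C3: the E geometry of 13 is transferred suprafacially (closure anti to silicon in the stepwise limit leads to the same result), which gives 2,3-trans. C4: the ring B aryl lies endo over the E-configured quinone methide, which gives 2,4-cis and with it the all-trans triad. Absolute sense: the phosphate bound to the quinone methide oxygen shields one face, and since the catechin unit is already a single enantiomer an adduct from the other face is a diastereomer that chromatography can remove. Selectivity needed: ring closure has to outrun loss of silicon from the β-silyl cation and Friedel–Crafts attack by other arenes; the tethered oxygen nucleophile, the absence of an external nucleophile for silicon, the excess of 13 and the bromine that blocks C6 serve this.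

Step 10
Reactants: 15 7,3',4'-tri-O-benzyl-3-deoxy-3-(benzyldimethylsilyl)fisetinidol-(4α→8)-6-bromo-3,5,7,3',4'-penta-O-benzylcatechin
Product: 17 7,3',4'-tri-O-benzylfisetinidol-(4α→8)-6-bromo-3,5,7,3',4'-penta-O-benzylcatechin, via fluorosilane 16 (not isolated)
Conditions: Bu4NF (3 equiv), THF, 0 °C → rt; then KHCO3, 30% aq H2O2, MeOH/THF, rt → 40 °C
Reagents that add atoms: hydrogen peroxide, OO
Why: Tamao–Fleming oxidation of a benzyldimethylsilyl group: fluoride expels the benzyl group as toluene to give 16, hydroperoxide adds to silicon, and C3 migrates from silicon to oxygen with retention, so the hydroxyl takes the place and configuration of silicon (3S, all-trans). Benzyl ethers, the aryl bromide and the C4–aryl bond are inert to mildly basic peroxide.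

Step 11
Reactants: 17 7,3',4'-tri-O-benzylfisetinidol-(4α→8)-6-bromo-3,5,7,3',4'-penta-O-benzylcatechin
Product: 18 3,7,3',4'-tetra-O-benzylfisetinidol-(4α→8)-6-bromo-3,5,7,3',4'-penta-O-benzylcatechin
Conditions: NaH, BnBr, Bu4NI (cat.), DMF, 0 °C → rt
Reagents that add atoms: benzyl bromide, BrCc1ccccc1
Why: Williamson etherification of the hindered secondary alkoxide with a small, reactive electrophile under iodide catalysis; with no free phenol in the molecule no stereocentre can epimerise, and the later organolithium steps meet no acidic proton.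

Step 12
Reactants: 19 5-bromo-2,4-dihydroxybenzaldehyde
Product: 20 4-(benzyloxy)-5-bromo-2-hydroxybenzaldehyde
Conditions: BnBr (1.05 equiv), NaHCO3, KI (cat.), MeCN, 80 °C
Reagents that add atoms: benzyl bromide, BrCc1ccccc1
Why: Williamson etherification as in step 4; the hydrogen-bonded 2-hydroxyl stays free and the 4-hydroxyl, made more acidic by the ortho bromine, is alkylated.

Step 13
Reactants: 18 3,7,3',4'-tetra-O-benzylfisetinidol-(4α→8)-6-bromo-3,5,7,3',4'-penta-O-benzylcatechin; 20 4-(benzyloxy)-5-bromo-2-hydroxybenzaldehyde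
Product: 23 [8-(3,7,3',4'-tetra-O-benzylfisetinidol-4α-yl)-3,5,7,3',4'-penta-O-benzylcatechin-6-yl](4-benzyloxy-5-bromo-2-hydroxyphenyl)methanol as a mixture of carbinol epimers, via aryllithium 21 (not isolated), via sodium phenoxide 22 (not isolated)
Conditions: 18, n-BuLi (1.05 equiv), THF, −78 °C, 15 min; then 22 (from 20, NaH, THF, 0 °C), −78 → −20 °C; aq NH4Cl; SiO2 deactivated by Et3N
Reagents that add atoms: none
Why: Bromine–lithium exchange at C6 of unit 3 gives an aryllithium stabilised by two flanking benzyloxy groups, and 1,2-addition to the aldehyde of 22 follows. Exchange with the aryl bromide of 22 is not expected, because it would place lithium on an electron-rich phenoxide ring.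

Step 14
Reactants: 23 [8-(3,7,3',4'-tetra-O-benzylfisetinidol-4α-yl)-3,5,7,3',4'-penta-O-benzylcatechin-6-yl](4-benzyloxy-5-bromo-2-hydroxyphenyl)methanol; 13 (E)-benzyl[2-(3,4-bis(benzyloxy)phenyl)ethenyl]dimethylsilane
Product: 25 6-bromo-7,3',4'-tri-O-benzyl-3-deoxy-3-(benzyldimethylsilyl)fisetinidol-(4α→6)-[3,7,3',4'-tetra-O-benzylfisetinidol-(4α→8)]-3,5,7,3',4'-penta-O-benzylcatechin, via quinone methide 24 (not isolated)
Conditions: TRIP (10 mol %), 13 (2.5 equiv), 5 Å MS, toluene, 0 °C → rt
Reagents that add atoms: none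
Why: Proposed new method: as in step 9 the acid turns 23 into quinone methide 24, the silicon-bearing carbon of 13 adds to the methide carbon, and the ring A oxygen closes on the benzylic, β-silyl carbon (closest known type: phosphoric acid-catalysed quinone methide/styrene [4+2] cycloaddition to 2,4-cis-diarylchromans). The E alkene gives 2,3-trans, the endo aryl gives 2,4-cis, the catalyst chooses the face, and a wrong-face adduct is a separable diastereomer. The bromine on the quinone methide ring is a spectator and becomes the C6 handle of unit 2.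

Step 15
Reactants: 25 6-bromo-7,3',4'-tri-O-benzyl-3-deoxy-3-(benzyldimethylsilyl)fisetinidol-(4α→6)-[3,7,3',4'-tetra-O-benzylfisetinidol-(4α→8)]-3,5,7,3',4'-penta-O-benzylcatechin
Product: 27 6-bromo-7,3',4'-tri-O-benzylfisetinidol-(4α→6)-[3,7,3',4'-tetra-O-benzylfisetinidol-(4α→8)]-3,5,7,3',4'-penta-O-benzylcatechin, via fluorosilane 26 (not isolated)
Conditions: Bu4NF (3 equiv), THF, 0 °C → rt; then KHCO3, 30% aq H2O2, MeOH/THF, rt → 40 °C
Reagents that add atoms: hydrogen peroxide, OO
Why: Tamao–Fleming oxidation as in step 10; migration of C3 of unit 2 from silicon to oxygen goes with retention, and the aryl bromide is untouched.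

Step 16
Reactants: 27 6-bromo-7,3',4'-tri-O-benzylfisetinidol-(4α→6)-[3,7,3',4'-tetra-O-benzylfisetinidol-(4α→8)]-3,5,7,3',4'-penta-O-benzylcatechin
Product: 28 6-bromo-3,7,3',4'-tetra-O-benzylfisetinidol-(4α→6)-[3,7,3',4'-tetra-O-benzylfisetinidol-(4α→8)]-3,5,7,3',4'-penta-O-benzylcatechin
Conditions: NaH, BnBr, Bu4NI (cat.), DMF, 0 °C → rt
Reagents that add atoms: benzyl bromide, BrCc1ccccc1
Why: Williamson etherification of the secondary alkoxide as in step 11.

Step 17
Reactants: 28 6-bromo-3,7,3',4'-tetra-O-benzylfisetinidol-(4α→6)-[3,7,3',4'-tetra-O-benzylfisetinidol-(4α→8)]-3,5,7,3',4'-penta-O-benzylcatechin; 7 sodium 5-(benzyloxy)-2-formylphenolate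
Product: 30 6-[(4-benzyloxy-2-hydroxyphenyl)(hydroxy)methyl]-3,7,3',4'-tetra-O-benzylfisetinidol-(4α→6)-[3,7,3',4'-tetra-O-benzylfisetinidol-(4α→8)]-3,5,7,3',4'-penta-O-benzylcatechin as a mixture of carbinol epimers, via aryllithium 29 (not isolated)
Conditions: 28, n-BuLi (1.05 equiv), THF, −78 °C, 15 min; then 7 (1.2 equiv) in THF, −78 → −20 °C; aq NH4Cl; SiO2 deactivated by Et3N
Reagents that add atoms: none
Why: Bromine–lithium exchange at C6 of unit 2 (ortho to the 7-benzyloxy group, the only bromine in the molecule) and 1,2-addition of the aryllithium to the aldehyde of the stored salt 7.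

Step 18
Reactants: 30 6-[(4-benzyloxy-2-hydroxyphenyl)(hydroxy)methyl]-3,7,3',4'-tetra-O-benzylfisetinidol-(4α→6)-[3,7,3',4'-tetra-O-benzylfisetinidol-(4α→8)]-3,5,7,3',4'-penta-O-benzylcatechin; 13 (E)-benzyl[2-(3,4-bis(benzyloxy)phenyl)ethenyl]dimethylsilane
Product: 32 7,3',4'-tri-O-benzyl-3-deoxy-3-(benzyldimethylsilyl)fisetinidol-(4α→6)-3,7,3',4'-tetra-O-benzylfisetinidol-(4α→6)-[3,7,3',4'-tetra-O-benzylfisetinidol-(4α→8)]-3,5,7,3',4'-penta-O-benzylcatechin, via quinone methide 31 (not isolated)
Conditions: TRIP (10 mol %), 13 (2.5 equiv), 5 Å MS, toluene, 0 °C → rt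
Reagents that add atoms: none
Why: Proposed new method: the same acid-catalysed dehydration to quinone methide 31 and asynchronous [4+2] addition of the β-silylstyrene as in step 9 (closest known type: phosphoric acid-catalysed quinone methide/styrene cycloaddition). The silicon carbon bonds to the methide carbon and oxygen closes on the benzylic carbon; E geometry and endo aryl give the all-trans triad of unit 1, and the catalyst sets the face.

Step 19
Reactants: 32 7,3',4'-tri-O-benzyl-3-deoxy-3-(benzyldimethylsilyl)fisetinidol-(4α→6)-3,7,3',4'-tetra-O-benzylfisetinidol-(4α→6)-[3,7,3',4'-tetra-O-benzylfisetinidol-(4α→8)]-3,5,7,3',4'-penta-O-benzylcatechin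
Product: 34 hexadeca-O-benzyl ether of the target with a free 3-hydroxyl on unit 1, via fluorosilane 33 (not isolated)
Conditions: Bu4NF (3 equiv), THF, 0 °C → rt; then KHCO3, 30% aq H2O2, MeOH/THF, rt → 40 °C
Reagents that add atoms: hydrogen peroxide, OO
Why: Tamao–Fleming oxidation as in step 10, with retention at C3 of unit 1.

Step 20
Reactants: 34 hexadeca-O-benzyl ether of the target with a free 3-hydroxyl on unit 1
Product: 35 fisetinidol-(4α→6)-fisetinidol-(4α→6)-[fisetinidol-(4α→8)]-catechin (CNP0263622.1)
Conditions: H2 (1 atm), Pd(OH)2/C, THF/MeOH/H2O, rt; filtration under argon, lyophilisation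
Reagents that add atoms: none
Why: Heterogeneous hydrogenolysis of sixteen benzyl ethers; under these neutral conditions the benzylic C2–O1 and C4–aryl bonds of flavans are expected to survive, as with benzylated oligoflavanoids in general, and no stereocentre is touched.

## Compound list

1 | (+)-catechin, (2R,3S) | Oc1cc(O)c2c(c1)O[C@H](c1ccc(O)c(O)c1)[C@@H](O)C2 | starting material
2 | 3,5,7,3',4'-penta-O-benzylcatechin | c1c(OCc5ccccc5)cc(OCc5ccccc5)c2c1O[C@H](c1ccc(OCc5ccccc5)c(OCc5ccccc5)c1)[C@@H](OCc5ccccc5)C2 | intermediate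
3 | 8-iodo-3,5,7,3',4'-penta-O-benzylcatechin | Ic1c(OCc5ccccc5)cc(OCc5ccccc5)c2c1O[C@H](c1ccc(OCc5ccccc5)c(OCc5ccccc5)c1)[C@@H](OCc5ccccc5)C2 | intermediate
4 | 6-bromo-8-iodo-3,5,7,3',4'-penta-O-benzylcatechin | Ic1c(OCc5ccccc5)c(Br)c(OCc5ccccc5)c2c1O[C@H](c1ccc(OCc5ccccc5)c(OCc5ccccc5)c1)[C@@H](OCc5ccccc5)C2 | intermediate
5 | 2,4-dihydroxybenzaldehyde | O=Cc1ccc(O)cc1O | starting material
6 | 4-(benzyloxy)-2-hydroxybenzaldehyde | O=Cc1ccc(OCc2ccccc2)cc1O | intermediate
7 | sodium 5-(benzyloxy)-2-formylphenolate | [Na+].[O-]c1cc(OCc2ccccc2)ccc1C=O | intermediate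
8 | (6-bromo-penta-O-benzylcatechin-8-yl)lithium | [Li]c1c(OCc5ccccc5)c(Br)c(OCc5ccccc5)c2c1O[C@H](c1ccc(OCc5ccccc5)c(OCc5ccccc5)c1)[C@@H](OCc5ccccc5)C2 | intermediate (not isolated)
9 | (6-bromo-3,5,7,3',4'-penta-O-benzylcatechin-8-yl)(4-benzyloxy-2-hydroxyphenyl)methanol, both carbinol epimers | OC(c1ccc(OCc5ccccc5)cc1O)c1c(OCc5ccccc5)c(Br)c(OCc5ccccc5)c2c1O[C@H](c1ccc(OCc5ccccc5)c(OCc5ccccc5)c1)[C@@H](OCc5ccccc5)C2 | intermediate
10 | 3,4-bis(benzyloxy)benzaldehyde | O=Cc1ccc(OCc2ccccc2)c(OCc2ccccc2)c1 | starting material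
11 | 1,2-bis(benzyloxy)-4-ethynylbenzene | C#Cc1ccc(OCc2ccccc2)c(OCc2ccccc2)c1 | intermediate
12 | benzyldimethylsilane | C[SiH](C)Cc1ccccc1 | starting material
13 | (E)-benzyl[2-(3,4-bis(benzyloxy)phenyl)ethenyl]dimethylsilane | C[Si](C)(Cc1ccccc1)/C=C/c1ccc(OCc2ccccc2)c(OCc2ccccc2)c1 | intermediate
14 | ortho-quinone methide from 9: 3-(benzyloxy)-6-[(6-bromo-penta-O-benzylcatechin-8-yl)methylidene]cyclohexa-2,4-dien-1-one | O=C1C=C(OCc5ccccc5)C=CC1=Cc1c(OCc5ccccc5)c(Br)c(OCc5ccccc5)c2c1O[C@H](c1ccc(OCc5ccccc5)c(OCc5ccccc5)c1)[C@@H](OCc5ccccc5)C2 | intermediate (not isolated)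
15 | 7,3',4'-tri-O-benzyl-3-deoxy-3-(benzyldimethylsilyl)fisetinidol-(4α→8)-6-bromo-penta-O-benzylcatechin (unit 4 2R,3S, all-trans, silicon on C3) | Brc1c(OCc5ccccc5)c2c(c([C@@H]3c4ccc(OCc5ccccc5)cc4O[C@H](c4ccc(OCc5ccccc5)c(OCc5ccccc5)c4)[C@H]3[Si](C)(C)Cc5ccccc5)c1OCc5ccccc5)O[C@H](c1ccc(OCc5ccccc5)c(OCc5ccccc5)c1)[C@@H](OCc5ccccc5)C2 | intermediate
16 | fluorodimethylsilyl analogue of 15 | Brc1c(OCc5ccccc5)c2c(c([C@@H]3c4ccc(OCc5ccccc5)cc4O[C@H](c4ccc(OCc5ccccc5)c(OCc5ccccc5)c4)[C@H]3[Si](C)(C)F)c1OCc5ccccc5)O[C@H](c1ccc(OCc5ccccc5)c(OCc5ccccc5)c1)[C@@H](OCc5ccccc5)C2 | intermediate (not isolated)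
17 | 7,3',4'-tri-O-benzylfisetinidol-(4α→8)-6-bromo-penta-O-benzylcatechin (free 3-hydroxyl on unit 4) | Brc1c(OCc5ccccc5)c2c(c([C@@H]3c4ccc(OCc5ccccc5)cc4O[C@H](c4ccc(OCc5ccccc5)c(OCc5ccccc5)c4)[C@H]3O)c1OCc5ccccc5)O[C@H](c1ccc(OCc5ccccc5)c(OCc5ccccc5)c1)[C@@H](OCc5ccccc5)C2 | intermediate
18 | 3,7,3',4'-tetra-O-benzylfisetinidol-(4α→8)-6-bromo-penta-O-benzylcatechin | Brc1c(OCc5ccccc5)c2c(c([C@@H]3c4ccc(OCc5ccccc5)cc4O[C@H](c4ccc(OCc5ccccc5)c(OCc5ccccc5)c4)[C@H]3OCc5ccccc5)c1OCc5ccccc5)O[C@H](c1ccc(OCc5ccccc5)c(OCc5ccccc5)c1)[C@@H](OCc5ccccc5)C2 | intermediate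
19 | 5-bromo-2,4-dihydroxybenzaldehyde | O=Cc1cc(Br)c(O)cc1O | starting material
20 | 4-(benzyloxy)-5-bromo-2-hydroxybenzaldehyde | O=Cc1cc(Br)c(OCc2ccccc2)cc1O | intermediate
21 | aryllithium from 18 (lithium on C6 of unit 3) | [Li]c1c(OCc5ccccc5)c2c(c([C@@H]3c4ccc(OCc5ccccc5)cc4O[C@H](c4ccc(OCc5ccccc5)c(OCc5ccccc5)c4)[C@H]3OCc5ccccc5)c1OCc5ccccc5)O[C@H](c1ccc(OCc5ccccc5)c(OCc5ccccc5)c1)[C@@H](OCc5ccccc5)C2 | intermediate (not isolated)
22 | sodium 5-(benzyloxy)-4-bromo-2-formylphenolate | [Na+].[O-]c1cc(OCc2ccccc2)c(Br)cc1C=O | intermediate (not isolated)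
23 | [8-(tetra-O-benzylfisetinidol-4α-yl)-penta-O-benzylcatechin-6-yl](4-benzyloxy-5-bromo-2-hydroxyphenyl)methanol, both carbinol epimers | OC(c1cc(Br)c(OCc5ccccc5)cc1O)c1c(OCc5ccccc5)c2c(c([C@@H]3c4ccc(OCc5ccccc5)cc4O[C@H](c4ccc(OCc5ccccc5)c(OCc5ccccc5)c4)[C@H]3OCc5ccccc5)c1OCc5ccccc5)O[C@H](c1ccc(OCc5ccccc5)c(OCc5ccccc5)c1)[C@@H](OCc5ccccc5)C2 | intermediate
24 | ortho-quinone methide from 23 | O=C1C=C(OCc5ccccc5)C(Br)=CC1=Cc1c(OCc5ccccc5)c2c(c([C@@H]3c4ccc(OCc5ccccc5)cc4O[C@H](c4ccc(OCc5ccccc5)c(OCc5ccccc5)c4)[C@H]3OCc5ccccc5)c1OCc5ccccc5)O[C@H](c1ccc(OCc5ccccc5)c(OCc5ccccc5)c1)[C@@H](OCc5ccccc5)C2 | intermediate (not isolated)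
25 | 6-bromo-7,3',4'-tri-O-benzyl-3-deoxy-3-(benzyldimethylsilyl)fisetinidol-(4α→6)-[3,7,3',4'-tetra-O-benzylfisetinidol-(4α→8)]-penta-O-benzylcatechin | Brc1cc2c(cc1OCc5ccccc5)O[C@H](c1ccc(OCc5ccccc5)c(OCc5ccccc5)c1)[C@@H]([Si](C)(C)Cc5ccccc5)[C@@H]2c1c(OCc5ccccc5)c2c(c([C@@H]3c4ccc(OCc5ccccc5)cc4O[C@H](c4ccc(OCc5ccccc5)c(OCc5ccccc5)c4)[C@H]3OCc5ccccc5)c1OCc5ccccc5)O[C@H](c1ccc(OCc5ccccc5)c(OCc5ccccc5)c1)[C@@H](OCc5ccccc5)C2 | intermediate
26 | fluorodimethylsilyl analogue of 25 | Brc1cc2c(cc1OCc5ccccc5)O[C@H](c1ccc(OCc5ccccc5)c(OCc5ccccc5)c1)[C@@H]([Si](C)(C)F)[C@@H]2c1c(OCc5ccccc5)c2c(c([C@@H]3c4ccc(OCc5ccccc5)cc4O[C@H](c4ccc(OCc5ccccc5)c(OCc5ccccc5)c4)[C@H]3OCc5ccccc5)c1OCc5ccccc5)O[C@H](c1ccc(OCc5ccccc5)c(OCc5ccccc5)c1)[C@@H](OCc5ccccc5)C2 | intermediate (not isolated)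
27 | 6-bromo-7,3',4'-tri-O-benzylfisetinidol-(4α→6)-[tetra-O-benzylfisetinidol-(4α→8)]-penta-O-benzylcatechin (free 3-hydroxyl on unit 2) | Brc1cc2c(cc1OCc5ccccc5)O[C@H](c1ccc(OCc5ccccc5)c(OCc5ccccc5)c1)[C@@H](O)[C@@H]2c1c(OCc5ccccc5)c2c(c([C@@H]3c4ccc(OCc5ccccc5)cc4O[C@H](c4ccc(OCc5ccccc5)c(OCc5ccccc5)c4)[C@H]3OCc5ccccc5)c1OCc5ccccc5)O[C@H](c1ccc(OCc5ccccc5)c(OCc5ccccc5)c1)[C@@H](OCc5ccccc5)C2 | intermediate
28 | 6-bromo-3,7,3',4'-tetra-O-benzylfisetinidol-(4α→6)-[tetra-O-benzylfisetinidol-(4α→8)]-penta-O-benzylcatechin | Brc1cc2c(cc1OCc5ccccc5)O[C@H](c1ccc(OCc5ccccc5)c(OCc5ccccc5)c1)[C@@H](OCc5ccccc5)[C@@H]2c1c(OCc5ccccc5)c2c(c([C@@H]3c4ccc(OCc5ccccc5)cc4O[C@H](c4ccc(OCc5ccccc5)c(OCc5ccccc5)c4)[C@H]3OCc5ccccc5)c1OCc5ccccc5)O[C@H](c1ccc(OCc5ccccc5)c(OCc5ccccc5)c1)[C@@H](OCc5ccccc5)C2 | intermediate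
29 | aryllithium from 28 (lithium on C6 of unit 2) | [Li]c1cc2c(cc1OCc5ccccc5)O[C@H](c1ccc(OCc5ccccc5)c(OCc5ccccc5)c1)[C@@H](OCc5ccccc5)[C@@H]2c1c(OCc5ccccc5)c2c(c([C@@H]3c4ccc(OCc5ccccc5)cc4O[C@H](c4ccc(OCc5ccccc5)c(OCc5ccccc5)c4)[C@H]3OCc5ccccc5)c1OCc5ccccc5)O[C@H](c1ccc(OCc5ccccc5)c(OCc5ccccc5)c1)[C@@H](OCc5ccccc5)C2 | intermediate (not isolated)
30 | 6-[(4-benzyloxy-2-hydroxyphenyl)(hydroxy)methyl]-3,7,3',4'-tetra-O-benzylfisetinidol-(4α→6)-[tetra-O-benzylfisetinidol-(4α→8)]-penta-O-benzylcatechin, both carbinol epimers | OC(c1ccc(OCc5ccccc5)cc1O)c1cc2c(cc1OCc5ccccc5)O[C@H](c1ccc(OCc5ccccc5)c(OCc5ccccc5)c1)[C@@H](OCc5ccccc5)[C@@H]2c1c(OCc5ccccc5)c2c(c([C@@H]3c4ccc(OCc5ccccc5)cc4O[C@H](c4ccc(OCc5ccccc5)c(OCc5ccccc5)c4)[C@H]3OCc5ccccc5)c1OCc5ccccc5)O[C@H](c1ccc(OCc5ccccc5)c(OCc5ccccc5)c1)[C@@H](OCc5ccccc5)C2 | intermediate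
31 | ortho-quinone methide from 30 | O=C1C=C(OCc5ccccc5)C=CC1=Cc1cc2c(cc1OCc5ccccc5)O[C@H](c1ccc(OCc5ccccc5)c(OCc5ccccc5)c1)[C@@H](OCc5ccccc5)[C@@H]2c1c(OCc5ccccc5)c2c(c([C@@H]3c4ccc(OCc5ccccc5)cc4O[C@H](c4ccc(OCc5ccccc5)c(OCc5ccccc5)c4)[C@H]3OCc5ccccc5)c1OCc5ccccc5)O[C@H](c1ccc(OCc5ccccc5)c(OCc5ccccc5)c1)[C@@H](OCc5ccccc5)C2 | intermediate (not isolated)
32 | 7,3',4'-tri-O-benzyl-3-deoxy-3-(benzyldimethylsilyl)fisetinidol-(4α→6)-tetra-O-benzylfisetinidol-(4α→6)-[tetra-O-benzylfisetinidol-(4α→8)]-penta-O-benzylcatechin | c5ccccc5COc1ccc2c(c1)O[C@H](c1ccc(OCc5ccccc5)c(OCc5ccccc5)c1)[C@@H]([Si](C)(C)Cc5ccccc5)[C@@H]2c1cc2c(cc1OCc5ccccc5)O[C@H](c1ccc(OCc5ccccc5)c(OCc5ccccc5)c1)[C@@H](OCc5ccccc5)[C@@H]2c1c(OCc5ccccc5)c2c(c([C@@H]3c4ccc(OCc5ccccc5)cc4O[C@H](c4ccc(OCc5ccccc5)c(OCc5ccccc5)c4)[C@H]3OCc5ccccc5)c1OCc5ccccc5)O[C@H](c1ccc(OCc5ccccc5)c(OCc5ccccc5)c1)[C@@H](OCc5ccccc5)C2 | intermediate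
33 | fluorodimethylsilyl analogue of 32 | c5ccccc5COc1ccc2c(c1)O[C@H](c1ccc(OCc5ccccc5)c(OCc5ccccc5)c1)[C@@H]([Si](C)(C)F)[C@@H]2c1cc2c(cc1OCc5ccccc5)O[C@H](c1ccc(OCc5ccccc5)c(OCc5ccccc5)c1)[C@@H](OCc5ccccc5)[C@@H]2c1c(OCc5ccccc5)c2c(c([C@@H]3c4ccc(OCc5ccccc5)cc4O[C@H](c4ccc(OCc5ccccc5)c(OCc5ccccc5)c4)[C@H]3OCc5ccccc5)c1OCc5ccccc5)O[C@H](c1ccc(OCc5ccccc5)c(OCc5ccccc5)c1)[C@@H](OCc5ccccc5)C2 | intermediate (not isolated)
34 | hexadeca-O-benzyl ether of the target, free 3-hydroxyl on unit 1 | c5ccccc5COc1ccc2c(c1)O[C@H](c1ccc(OCc5ccccc5)c(OCc5ccccc5)c1)[C@@H](O)[C@@H]2c1cc2c(cc1OCc5ccccc5)O[C@H](c1ccc(OCc5ccccc5)c(OCc5ccccc5)c1)[C@@H](OCc5ccccc5)[C@@H]2c1c(OCc5ccccc5)c2c(c([C@@H]3c4ccc(OCc5ccccc5)cc4O[C@H](c4ccc(OCc5ccccc5)c(OCc5ccccc5)c4)[C@H]3OCc5ccccc5)c1OCc5ccccc5)O[C@H](c1ccc(OCc5ccccc5)c(OCc5ccccc5)c1)[C@@H](OCc5ccccc5)C2 | intermediate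
35 | fisetinidol-(4α→6)-fisetinidol-(4α→6)-[fisetinidol-(4α→8)]-catechin | Oc1ccc2c(c1)O[C@H](c1ccc(O)c(O)c1)[C@@H](O)[C@@H]2c1cc2c(cc1O)O[C@H](c1ccc(O)c(O)c1)[C@@H](O)[C@@H]2c1c(O)c2c(c([C@@H]3c4ccc(O)cc4O[C@H](c4ccc(O)c(O)c4)[C@H]3O)c1O)O[C@H](c1ccc(O)c(O)c1)[C@@H](O)C2 | target

## Step count and least certain steps

Total step count: 20. Longest linear sequence: 15 steps (steps 1, 2, 3, 6, 9, 10, 11, 13, 14, 15, 16, 17, 18, 19, 20).

Step 9 (key step, new method). The most likely failures are loss of silicon from the benzylic, β-silyl cation before the ring oxygen closes (vinyl substitution in place of annulation), slow addition to the strongly stabilised cation so that Friedel–Crafts self-condensation takes over, and weak facial control by the catalyst. The fallback uses known chemistry, sets out from 9 and 11 and returns at 17. Compound 9 and alkyne 11 are combined under diphenyl phosphate catalysis in CH2Cl2, the known acid-catalysed [4+2] addition of ortho-quinone methides to aryl alkynes. This should give the 2,4-diaryl-4H-chromene F1 together with its C4 epimer, which is a diastereomer and is separated. Hydroboration–oxidation (BH3·SMe2, THF; then NaOH, H2O2) of the enol ether double bond places boron on C3 anti to the C4 aryl group and hydrogen on C2 on the same face. This is the known route from 4-substituted flav-2-enes to 2,3-trans-3,4-trans-flavan-3-ols and gives 17 without silicon. The price is no control at C4 in the cycloaddition.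

Step 14 (new method). The methide carbon now sits on C6 of unit 3 between two benzyloxy groups, so bond formation is slower than in step 9 and silicon loss or a mismatched pairing of catalyst and substrate becomes more likely. The fallback uses known chemistry, sets out from 23 and 11 and returns at 27. Acid-catalysed addition of the quinone methide to alkyne 11 should give the 4H-chromene F2 (4α epimer separated from its diastereomer). Hydroboration–oxidation as above then gives 27, with the bromine on C6 of unit 2 untouched.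

Step 18 (new method). The substrate is large and the quinone methide is the least stabilised of the three, so the likely failures are oligomerisation through attack of resorcinol-type ring positions and poor fit in the catalyst pocket with loss of facial control. The fallback uses known chemistry, sets out from 30 and 11 and returns at 34. Acid-catalysed addition to alkyne 11 should give the 4H-chromene F3 (diastereomers separated), and hydroboration–oxidation then gives 34.

Step 10 (the same holds for steps 15 and 19). The most likely failure is β-elimination: fluoride on silicon can expel the ring oxygen O1 as a phenoxide, since the C3–Si and C2–O1 bonds are anti-periplanar in the all-equatorial conformer, and ring C opens instead of being oxidised. The fallback turns this reaction into the route, sets out from 15 and returns at 17. The elimination is driven to completion (Bu4NF, THF, 50 °C) and should give the E-configured 1,3-diarylpropenyl phenol F4. Shi epoxidation of the E alkene (fructose-derived ketone, KHSO5, buffered) on the face that leads to the 3S alcohol should give the trans-epoxide F5. Camphorsulfonic acid in CH2Cl2 then closes ring C by 6-endo attack of the phenol on the benzylic epoxide carbon with inversion, the established way from such epoxides to 2,3-trans-flavan-3-ols, and gives 17.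

Step 3 (together with step 2). The most likely failure is halogen scrambling: ipso attack of the bromine electrophile at the iodine-bearing C8, or incomplete C8 selectivity in the iodination, would give regioisomeric dihalides that are hard to separate and would misplace the carbinol. The fallback sets out from 2 and returns at 15. Bromination of 2 with NBS, whose C8 selectivity is established, gives the 8-bromide F6. Bromine–lithium exchange and addition to 7 give the bromine-free carbinol F7. Cycloaddition with 13 as in step 9 gives the bromine-free silyl dimer F8. NBS then brominates C6 of unit 3, the only phloroglucinol-type CH, to give 15. The price is an unblocked C6 during the cycloaddition.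

## Further compounds

F1 | step 9 | 7,3',4'-tri-O-benzylflav-2-en-4α-yl-(4→8)-6-bromo-penta-O-benzylcatechin (2,4-diaryl-4H-chromene, C4 as in 15) | Brc1c(OCc5ccccc5)c2c(c([C@@H]3c4ccc(OCc5ccccc5)cc4OC(c4ccc(OCc5ccccc5)c(OCc5ccccc5)c4)=C3)c1OCc5ccccc5)O[C@H](c1ccc(OCc5ccccc5)c(OCc5ccccc5)c1)[C@@H](OCc5ccccc5)C2
F2 | step 14 | 6-bromo-7,3',4'-tri-O-benzylflav-2-en-4α-yl-(4→6)-[tetra-O-benzylfisetinidol-(4α→8)]-penta-O-benzylcatechin | Brc1cc2c(cc1OCc5ccccc5)OC(c1ccc(OCc5ccccc5)c(OCc5ccccc5)c1)=C[C@@H]2c1c(OCc5ccccc5)c2c(c([C@@H]3c4ccc(OCc5ccccc5)cc4O[C@H](c4ccc(OCc5ccccc5)c(OCc5ccccc5)c4)[C@H]3OCc5ccccc5)c1OCc5ccccc5)O[C@H](c1ccc(OCc5ccccc5)c(OCc5ccccc5)c1)[C@@H](OCc5ccccc5)C2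
F3 | step 18 | 7,3',4'-tri-O-benzylflav-2-en-4α-yl-(4→6)-tetra-O-benzylfisetinidol-(4α→6)-[tetra-O-benzylfisetinidol-(4α→8)]-penta-O-benzylcatechin | c5ccccc5COc1ccc2c(c1)OC(c1ccc(OCc5ccccc5)c(OCc5ccccc5)c1)=C[C@@H]2c1cc2c(cc1OCc5ccccc5)O[C@H](c1ccc(OCc5ccccc5)c(OCc5ccccc5)c1)[C@@H](OCc5ccccc5)[C@@H]2c1c(OCc5ccccc5)c2c(c([C@@H]3c4ccc(OCc5ccccc5)cc4O[C@H](c4ccc(OCc5ccccc5)c(OCc5ccccc5)c4)[C@H]3OCc5ccccc5)c1OCc5ccccc5)O[C@H](c1ccc(OCc5ccccc5)c(OCc5ccccc5)c1)[C@@H](OCc5ccccc5)C2
F4 | step 10 | 8-[(E)-1-(4-benzyloxy-2-hydroxyphenyl)-3-(3,4-bis(benzyloxy)phenyl)prop-2-en-1-yl]-6-bromo-penta-O-benzylcatechin (C4 as in 15) | Brc1c(OCc5ccccc5)c2c(c([C@H](c4ccc(OCc5ccccc5)cc4O)/C=C/c4ccc(OCc5ccccc5)c(OCc5ccccc5)c4)c1OCc5ccccc5)O[C@H](c1ccc(OCc5ccccc5)c(OCc5ccccc5)c1)[C@@H](OCc5ccccc5)C2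
F5 | step 10 | trans-epoxide of F4 (oxygen on the face of the later 3S hydroxyl) | Brc1c(OCc5ccccc5)c2c(c([C@H](c4ccc(OCc5ccccc5)cc4O)[C@@H]3O[C@H]3c4ccc(OCc5ccccc5)c(OCc5ccccc5)c4)c1OCc5ccccc5)O[C@H](c1ccc(OCc5ccccc5)c(OCc5ccccc5)c1)[C@@H](OCc5ccccc5)C2
F6 | step 3 | 8-bromo-3,5,7,3',4'-penta-O-benzylcatechin | Brc1c(OCc5ccccc5)cc(OCc5ccccc5)c2c1O[C@H](c1ccc(OCc5ccccc5)c(OCc5ccccc5)c1)[C@@H](OCc5ccccc5)C2
F7 | step 3 | (3,5,7,3',4'-penta-O-benzylcatechin-8-yl)(4-benzyloxy-2-hydroxyphenyl)methanol, both carbinol epimers | OC(c1ccc(OCc5ccccc5)cc1O)c1c(OCc5ccccc5)cc(OCc5ccccc5)c2c1O[C@H](c1ccc(OCc5ccccc5)c(OCc5ccccc5)c1)[C@@H](OCc5ccccc5)C2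
F8 | step 3 | 7,3',4'-tri-O-benzyl-3-deoxy-3-(benzyldimethylsilyl)fisetinidol-(4α→8)-penta-O-benzylcatechin | c1c(OCc5ccccc5)c2c(c([C@@H]3c4ccc(OCc5ccccc5)cc4O[C@H](c4ccc(OCc5ccccc5)c(OCc5ccccc5)c4)[C@H]3[Si](C)(C)Cc5ccccc5)c1OCc5ccccc5)O[C@H](c1ccc(OCc5ccccc5)c(OCc5ccccc5)c1)[C@@H](OCc5ccccc5)C2
A1 | alternative 1 | tetradeca-O-benzyl ether of the target with free 4'-hydroxyls on units 1, 2 and 4 | c5ccccc5COc1ccc2c(c1)O[C@H](c1ccc(O)c(OCc5ccccc5)c1)[C@@H](OCc5ccccc5)[C@@H]2c1cc2c(cc1OCc5ccccc5)O[C@H](c1ccc(O)c(OCc5ccccc5)c1)[C@@H](OCc5ccccc5)[C@@H]2c1c(OCc5ccccc5)c2c(c([C@@H]3c4ccc(OCc5ccccc5)cc4O[C@H](c4ccc(O)c(OCc5ccccc5)c4)[C@H]3OCc5ccccc5)c1OCc5ccccc5)O[C@H](c1ccc(OCc5ccccc5)c(OCc5ccccc5)c1)[C@@H](OCc5ccccc5)C2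
A2 | alternative 2 | 6-bromo-tri-O-benzylfisetinidol 3-acetate-(4α→6)-8-bromo-penta-O-benzylcatechin | Brc1cc2c(cc1OCc5ccccc5)O[C@H](c1ccc(OCc5ccccc5)c(OCc5ccccc5)c1)[C@@H](OC(C)=O)[C@@H]2c1c(OCc5ccccc5)c2c(c(Br)c1OCc5ccccc5)O[C@H](c1ccc(OCc5ccccc5)c(OCc5ccccc5)c1)[C@@H](OCc5ccccc5)C2
A3 | alternative 3 | tri-O-benzylfisetinidol-(4α→8)-penta-O-benzylcatechin with a free 3-hydroxyl on unit 4 | c1c(OCc5ccccc5)c2c(c([C@@H]3c4ccc(OCc5ccccc5)cc4O[C@H](c4ccc(OCc5ccccc5)c(OCc5ccccc5)c4)[C@H]3O)c1OCc5ccccc5)O[C@H](c1ccc(OCc5ccccc5)c(OCc5ccccc5)c1)[C@@H](OCc5ccccc5)C2
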